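**Retrosynthetic overview**
1. Target ⇐ reductive removal of two carboxyl-bound (S)-4-benzyloxazolidinone auxiliaries from a 2,5-diaryloxolane-3,4-dicarbonyl bis-imide; both CH2OH groups appear in this step.
2. Oxolane ring (the only ring made) ⇐ water addition to one end of a C2-symmetric 8–8' bis-quinone methide, then 5-exo closure of the new 7-OH on the other quinone methide.
3. Bis-quinone methide ⇐ chelate-templated, auxiliary-controlled oxidative 8–8' coupling of two identical N-sinapoyl imide phenoxyl radicals, in the same flask as line 2.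
4. N-sinapoyl imide ⇐ Heck coupling of 4-bromo-2,6-dimethoxyphenol with the N-acryloyl imide ⇐ (S)-4-benzyl-2-oxazolidinone and acryloyl chloride.
5. Bond order in the ring-forming cascade: C8–C8', then C7–OH, then O–C7' (ring closure).

Assumption: lignan numbering is used for each C6–C3 half (C7 benzylic, C8, C9); the target SMILES is read as the (2R,3R,4R,5S)-oxolane with the CH2OH groups trans, the aryl at the R benzylic carbon cis and the aryl at the S benzylic carbon trans to the neighbouring CH2OH.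

**Route**

Step 1
Reactants: 1 (4S)-4-benzyl-1,3-oxazolidin-2-one; 2 acryloyl chloride
Product: 3 (4S)-4-benzyl-3-(prop-2-enoyl)-1,3-oxazolidin-2-one
Conditions: MeMgBr, THF, 0 °C; then 2, −78 → 0 °C
Reagents that add atoms: none
Why: Evans N-acylation of the bromomagnesium salt of the oxazolidinone by the acid chloride, run cold so that acylation outruns acrylate polymerisation; the C4 stereocentre is untouched and no new one forms.

Step 2
Reactants: 3 (4S)-4-benzyl-3-(prop-2-enoyl)-1,3-oxazolidin-2-one; 4 4-bromo-2,6-dimethoxyphenol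
Product: 5 (4S)-4-benzyl-3-[(2E)-3-(4-hydroxy-3,5-dimethoxyphenyl)prop-2-enoyl]-1,3-oxazolidin-2-one
Conditions: Pd(OAc)2 (3 mol %), P(o-tol)3 (6 mol %), NaOAc, DMF, 100 °C
Reagents that add atoms: none
Why: Mizoroki–Heck reaction, in which zerovalent palladium inserts into the aryl–Br bond and syn-carbopalladation of the acrylimide followed by syn β-hydride elimination gives only the E-alkene, while the weak acetate base leaves the free phenol and the imide alone; no stereocentre forms.

Step 3
Reactants: 5 (4S)-4-benzyl-3-[(2E)-3-(4-hydroxy-3,5-dimethoxyphenyl)prop-2-enoyl]-1,3-oxazolidin-2-one (two molecules)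
Product: 8 (4S,4'S)-3,3'-[(2R,3S,4S,5S)-2,5-bis(4-hydroxy-3,5-dimethoxyphenyl)oxolane-3,4-dicarbonyl]bis(4-benzyl-1,3-oxazolidin-2-one), via bis-quinone methide 6 (not isolated), via hydroxy quinone methide 7 (not isolated)
Conditions: FeCl3 (2.2 equiv per 5), CH2Cl2/MeNO2 (10:1), −40 → −20 °C; then THF/H2O (4:1), citric acid, −40 → 0 °C
Reagents that add atoms: water, O
Why: Proposed new method: one FeCl3 per imide binds both carbonyl groups as the syn chelate with the enoyl unit s-cis (the geometry behind Evans Diels–Alder reactions and Sibi–Porter chelated imide radicals), a second FeCl3 oxidises the phenol to the phenoxyl radical as in the classical FeCl3 dimerisation of sinapate esters, and two chelated radicals join C8 to C8' on the faces turned away from the benzyl groups (Si at C8 of both halves, the sense known from oxidative homocoupling of Evans imide enolates) to give the (R,R) bis-quinone methide 6; water then adds to C7 of one quinone methide anti to the bulky other half with H8 eclipsing the exocyclic C=C (Felkin-type, gives the R carbinol of 7 and an aryl cis to its acyl neighbour) and this hydroxyl closes on the second quinone methide by 5-exo oxa-1,6-addition through the rotamer free of 1,3-allylic strain (S centre, aryl trans to its acyl neighbour), so phenol oxidative coupling, quinone methide hydration and cyclisation set all four ring stereocentres in one flask; closest known chemistry: FeCl3 oxidation of sinapate esters in aqueous acetone to 2,5-diaryloxolane-3,4-dicarboxylates and chelate-controlled radical reactions of N-acyloxazolidinones.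

Step 4
Reactants: 8 (4S,4'S)-3,3'-[(2R,3S,4S,5S)-2,5-bis(4-hydroxy-3,5-dimethoxyphenyl)oxolane-3,4-dicarbonyl]bis(4-benzyl-1,3-oxazolidin-2-one)
Product: 9 [(2R,3R,4R,5S)-2,5-bis(4-hydroxy-3,5-dimethoxyphenyl)oxolane-3,4-diyl]dimethanol
Conditions: LiBH4, MeOH, THF, 0 °C → rt; aq. NH4Cl
Reagents that add atoms: none
Why: Reductive cleavage of N-acyl oxazolidinones by LiBH4 (hydride adds to the exocyclic imide carbonyl, the auxiliary leaves and the aldehyde is reduced on) turns both acyl groups into the CH2OH groups and returns auxiliary 1, and no stereocentre is touched because the α-carbons are not enolised at 0 °C and the trans acyl groups cannot lactonise.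

**Compound list**
1 | (4S)-4-benzyl-1,3-oxazolidin-2-one | O=C1N[C@@H](Cc2ccccc2)CO1 | starting material
2 | acryloyl chloride (prop-2-enoyl chloride) | C=CC(=O)Cl | starting material
3 | (4S)-4-benzyl-3-(prop-2-enoyl)-1,3-oxazolidin-2-one | C=CC(=O)N1[C@@H](Cc2ccccc2)COC1=O | intermediate
4 | 4-bromo-2,6-dimethoxyphenol | COc1cc(Br)cc(OC)c1O | starting material
5 | (4S)-4-benzyl-3-[(2E)-3-(4-hydroxy-3,5-dimethoxyphenyl)prop-2-enoyl]-1,3-oxazolidin-2-one | COc1cc(/C=C/C(=O)N2[C@@H](Cc3ccccc3)COC2=O)cc(OC)c1O | intermediate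
6 | (4S,4'S)-3,3'-{(2R,3R)-2,3-bis[(3,5-dimethoxy-4-oxocyclohexa-2,5-dien-1-ylidene)methyl]butanedioyl}bis(4-benzyl-1,3-oxazolidin-2-one) | COC1=CC(=C[C@@H](C(=O)N2[C@@H](Cc3ccccc3)COC2=O)[C@@H](C=C4C=C(OC)C(=O)C(OC)=C4)C(=O)N5[C@@H](Cc6ccccc6)COC5=O)C=C(OC)C1=O | intermediate
7 | (4S,4'S)-3,3'-{(2S,3R)-2-[(R)-hydroxy(4-hydroxy-3,5-dimethoxyphenyl)methyl]-3-[(3,5-dimethoxy-4-oxocyclohexa-2,5-dien-1-ylidene)methyl]butanedioyl}bis(4-benzyl-1,3-oxazolidin-2-one) | O[C@@H](c1cc(OC)c(O)c(OC)c1)[C@@H](C(=O)N2[C@@H](Cc3ccccc3)COC2=O)[C@@H](C=C4C=C(OC)C(=O)C(OC)=C4)C(=O)N5[C@@H](Cc6ccccc6)COC5=O | intermediate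
8 | (4S,4'S)-3,3'-[(2R,3S,4S,5S)-2,5-bis(4-hydroxy-3,5-dimethoxyphenyl)oxolane-3,4-dicarbonyl]bis(4-benzyl-1,3-oxazolidin-2-one) | COc1cc([C@H]2O[C@@H](c3cc(OC)c(O)c(OC)c3)[C@@H](C(=O)N4[C@@H](Cc5ccccc5)COC4=O)[C@@H]2C(=O)N6[C@@H](Cc7ccccc7)COC6=O)cc(OC)c1O | intermediate
9 | [(2R,3R,4R,5S)-2,5-bis(4-hydroxy-3,5-dimethoxyphenyl)oxolane-3,4-diyl]dimethanol | COc1cc([C@H]2O[C@@H](c3cc(OC)c(O)c(OC)c3)[C@@H](CO)[C@@H]2CO)cc(OC)c1O | target

**Step count and risk**

Total step count: 4. Longest linear sequence: 4 steps (1 and 2 → 3 → 5 → 8 → 9).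

The three steps most likely to fail, in order of risk:

Step 3 is the main risk. The bis-quinone methide can lose H8 and cyclise to the aryldihydronaphthalene instead of being hydrated. Facial control is lost if the iron chelate does not form. Hydration may also give the all-trans oxolane as a co-product, to be separated by chromatography. The fallback sets out from 5 and comes back to the route at 6; it makes the C8–C8' bond by enolate chemistry and forms the quinone methides afterwards. Silylation of 5 (TBSCl, imidazole, DMF) gives the silyl ether of the sinapoyl imide F1. Hydrogenation (H2, Pd/C, EtOAc) gives the saturated dihydrosinapoyl imide F2. Oxidative homocoupling of its lithium enolate (LDA, THF, −78 °C; then CuCl2) is steered by the auxiliary to the (R,R)-dibenzylsuccinyl bis-imide F3. TBAF buffered with AcOH frees the bis-phenol F4. Ag2O in CH2Cl2 oxidises both 4-alkyl-2,6-dimethoxyphenol units to quinone methides, which gives 6; the filtrate is run into THF/H2O with citric acid and continues to 8 as in step 3.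

Step 4 comes next. LiBH4 may attack the ring carbonyl of these hindered imides, or the basic medium may epimerise or β-eliminate the oxolane. The fallback sets out from 8 and comes back at 9; it removes the auxiliary and reduces in separate operations. MeOMgBr in MeOH at 0 °C exchanges both auxiliaries for methoxide and gives the dimethyl oxolane-3,4-dicarboxylate F5. LiAlH4 in THF at 0 °C then reduces F5 to 9.

Step 2 is third. The electron-rich bromophenol may react sluggishly and the acrylimide may polymerise or transfer its acyl group at 100 °C. The fallback sets out from 1 and comes back at 5; it replaces the Heck reaction by an olefination of an aldehyde. Acylation of 1 (n-BuLi, THF, −78 °C; bromoacetyl bromide) gives the bromoacetyl imide F6. PPh3 in toluene gives the phosphonium bromide F7. Aqueous NaOH/CH2Cl2 gives the stabilised ylide F8. Wittig reaction of F8 with commercial syringaldehyde (free phenol tolerated) in toluene at 80 °C gives 5 as the E-isomer.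

**Further compounds**
F1 | step 3 | (4S)-4-benzyl-3-[(2E)-3-{4-[(tert-butyldimethylsilyl)oxy]-3,5-dimethoxyphenyl}prop-2-enoyl]-1,3-oxazolidin-2-one | COc1cc(/C=C/C(=O)N2[C@@H](Cc3ccccc3)COC2=O)cc(OC)c1O[Si](C)(C)C(C)(C)C
F2 | step 3 | (4S)-4-benzyl-3-(3-{4-[(tert-butyldimethylsilyl)oxy]-3,5-dimethoxyphenyl}propanoyl)-1,3-oxazolidin-2-one | COc1cc(CCC(=O)N2[C@@H](Cc3ccccc3)COC2=O)cc(OC)c1O[Si](C)(C)C(C)(C)C
F3 | step 3 | (4S,4'S)-3,3'-{(2R,3R)-2,3-bis[(4-{[tert-butyl(dimethyl)silyl]oxy}-3,5-dimethoxyphenyl)methyl]butanedioyl}bis(4-benzyl-1,3-oxazolidin-2-one) | COc1cc(C[C@@H](C(=O)N2[C@@H](Cc3ccccc3)COC2=O)[C@@H](Cc4cc(OC)c(O[Si](C)(C)C(C)(C)C)c(OC)c4)C(=O)N5[C@@H](Cc6ccccc6)COC5=O)cc(OC)c1O[Si](C)(C)C(C)(C)C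
F4 | step 3 | (4S,4'S)-3,3'-{(2R,3R)-2,3-bis[(4-hydroxy-3,5-dimethoxyphenyl)methyl]butanedioyl}bis(4-benzyl-1,3-oxazolidin-2-one) | COc1cc(C[C@@H](C(=O)N2[C@@H](Cc3ccccc3)COC2=O)[C@@H](Cc4cc(OC)c(O)c(OC)c4)C(=O)N5[C@@H](Cc6ccccc6)COC5=O)cc(OC)c1O
F5 | step 4 | dimethyl (2R,3S,4S,5S)-2,5-bis(4-hydroxy-3,5-dimethoxyphenyl)oxolane-3,4-dicarboxylate | COc1cc([C@H]2O[C@@H](c3cc(OC)c(O)c(OC)c3)[C@@H](C(=O)OC)[C@@H]2C(=O)OC)cc(OC)c1O
F6 | step 2 | (4S)-4-benzyl-3-(bromoacetyl)-1,3-oxazolidin-2-one | O=C(CBr)N1[C@@H](Cc2ccccc2)COC1=O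
F7 | step 2 | {2-[(4S)-4-benzyl-2-oxo-1,3-oxazolidin-3-yl]-2-oxoethyl}(triphenyl)phosphonium bromide | O=C(C[P+](c1ccccc1)(c1ccccc1)c1ccccc1)N1[C@@H](Cc2ccccc2)COC1=O.[Br-]
F8 | step 2 | (4S)-4-benzyl-3-[(triphenylphosphoranylidene)acetyl]-1,3-oxazolidin-2-one | O=C(C=P(c1ccccc1)(c1ccccc1)c1ccccc1)N1[C@@H](Cc2ccccc2)COC1=O
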